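Numbering used throughout: C1–C9 are the bicyclo[3.3.1]nonane carbons (C1 carries the isobutyryl group, C2 and C4 are ketones, C5 carries geranyl, C6 is CH2, C7 is CH, C8 is CMe2, C9 is the bridging ketone). C27H2–C28H links C7 to C3. C29(Me)2–C23H2–C22H2 runs from C28 back to C3. Ring A is C1–C2–C3–C4–C5–C9, ring B is C1–C8–C7–C6–C5–C9, ring C is C3–C4–C5–C6–C7–C27–C28 and ring D is C3–C22–C23–C29–C28.

## The problem

The target is a bicyclo[3.3.1]nonane-2,4,9-trione (rings A and B) whose C3 and C7 are tied by the two-carbon bridge C28–C27 into a homoadamantane (seven-membered ring C). A cyclopentane (ring D) is spiro at C3 and fused along C3–C28. Five carbons are quaternary (C1, C3, C5, C8, C29), and two runs of crowded bonds (C1–C8 and C3–C28–C29) must be made. Of the five stereocentres, C1, C3, C5 and C7 are locked together by the cage: once C5 is set and the C7 substituent is endo, the others follow. C28 is the only free stereocentre, and its CMe2 arm (C29) must lie on the C2/C8 flank with its hydrogen on the C4/C6 flank, next to the C8 gem-dimethyl group. The geranyl chain rules out hydrogenation, ozonolysis and strong acid, and the non-enolisable triketone is open to retro-Claisen cleavage by nucleophilic base. Ring D has only two carbons (C22, C23) between C3 and C29, so the side arm on C3 must deliver two ring carbons and nothing else. The feature that makes the key step possible is that, in a precursor holding rings A and B only, an endo (axial) prenyl group on C7 places its C28=C29 double bond under C3 of the enolised 2,4-dione. A C3 radical can then close ring C on C28 (7-exo), and the resulting C29 radical sits five atoms from C23 of an allyl-type arm on C3, closing ring D (5-exo).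

## Retrosynthesis

**19 ⇒ 18.** The C23–H bond of 19 is traced to a C23–CHO group. The formyl carbon is the exocyclic atom that a 5-exo closure on C23 must leave behind, and a rhodium decarbonylation removes it without touching alkenes or ketones. Ozonolytic or hydrogenative removal of a larger residue would not survive the geranyl chain.

**18 ⇒ 16 (key disconnection).** C3–C28 and C29–C23 are cut together. This removes rings C and D, two quaternary centres (C3, C29) and the C28 stereocentre, and leaves bicycle 16 with three stereocentres and free rotation in both side chains. The forward reaction is an oxidative radical bicyclisation: the C3 radical must close on C28 from its endo lobe with the C27–C28 bond tilted toward C6, and the C29 radical must add to C23 of the enol pivalate before the first closure reverts. Cutting only one of the two bonds would leave a bridgehead C3 that cannot be substituted afterwards, so both bonds have to form while C3 is still a planar radical or enol carbon.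

**16 ⇒ 15 ⇒ 13.** The endo prenyl group is cut at C27–C28 after re-oxidising C27. Allylic carbonate 15 comes from a 2-methylprop-1-enyl organometallic and an endo C7 aldehyde. That aldehyde is stored as adamantane carbinol 13, its aldol adduct with C3, which guarantees the endo configuration because only the endo aldehyde can reach C3. The forward steps are a retro-aldol with organocerium capture and an allylic hydrogenolysis that puts hydride on C27.

**13 ⇒ 7 + 11.** C5–C6, C1–C8 and the aldol bond C3–C27 are cut, returning the flat acylphloroglucinol 7 and the three-carbon bis-electrophile 11. The forward alkylative dearomatisation–annulation makes ring B and the vicinal quaternary pair C1–C8, and a chiral ammonium ion pair sets C5 and with it the absolute configuration. It must start at the geranyl-bearing carbon.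

**7 ⇒ 3 + 6; 3 ⇒ 1 + 2; 6 ⇒ 4 + 5; 11 ⇒ 10 ⇒ 8 + 9.** Two successive C-allylations of phlorisobutyrophenone 1 install geranyl (from 2) and the 3-(pivaloyloxy)allyl arm (from 6, made from acrolein 4 and pivaloyl bromide 5). Enal 11 comes from 2-lithioacrolein acetal (from 8) and acetone 9 by way of acetal 10.

## Roads not taken

**Alternative 1:** the most obvious plan copies the presumed biosynthesis exactly. The 3-prenyl bicycle A1 would undergo the same Mn(OAc)3 cascade (7-exo, then 5-exo onto the C3 prenyl group) to the isopropenyl cage compound A2. A2 carries three carbons too many on C23. Excising them needs ozonolysis or hydroperoxide fragmentation of a 1,1-disubstituted alkene next to the two more electron-rich trisubstituted alkenes of geranyl. The chosen enol ester arm leaves a single formyl carbon that rhodium removes chemoselectively.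

**Alternative 2:** cut C7–C27 last. A spiro-fused methylenecyclopentane acid A3 would give a C7 radical by decarboxylation, 7-endo attack on the exocyclic methylene would close the cage, and hydrogen-atom transfer to the C28 radical from the open C6 flank would set C28. This makes C7 and C28 safe, but A3 needs C28 on the concave face of C3. Whichever carbon is attached to C3 second enters from the convex face, so the hindered C3–C28 bond would have to be made first by alkenylation of the dione. The run-up is longer than the whole chosen route.

**Alternative 3:** close ring C through an allene (C3 radical onto the central carbon of a C7 dimethylallenyl group) to the cage alkene A4, and set C28 by catalytic hydrogenation from the C6 flank to give the cage core A5. Hydrogenation cannot be done with geranyl present, so geranyl and isobutyryl would both have to be introduced afterwards by bridgehead enolate chemistry on a base-sensitive triketone. A bicycle with free bridgeheads and an endo C7 substituent also has no short access, because the dearomatisation route needs a quaternary C5. The chosen plan keeps both bridgehead groups from the first two steps.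

Key step: step 9

Assumption: the sense of induction of the cinchona-derived ammonium salt in step 6 is not known for this substrate; the pseudoenantiomer that delivers 13 is fixed in a first screen.

## Route

Step 1
Reactants: 1 phlorisobutyrophenone (2-methyl-1-(2,4,6-trihydroxyphenyl)propan-1-one); 2 geranyl bromide
Product: 3 3-geranylphlorisobutyrophenone (geranyl E)
Conditions: DBU, THF, 0 to 25 °C
Reagents that add atoms: none
Why: C-allylation of the acylphloroglucinol (a vinylogous acid) with an allylic bromide; one equivalent of bromide should keep it at mono-alkylation.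

Step 2
Reactants: 4 acrolein; 5 pivaloyl bromide
Product: 6 (E)-3-bromoprop-1-en-1-yl pivalate
Conditions: ZnCl2 (cat.), CH2Cl2, −20 to 0 °C
Reagents that add atoms: none
Why: Lewis-acid-promoted 1,4-addition of an acyl bromide to the enal gives the γ-bromo enol ester, as known for acetyl and benzoyl bromide; alkene geometry is of no consequence later.

Step 3
Reactants: 3 3-geranylphlorisobutyrophenone; 6 (E)-3-bromoprop-1-en-1-yl pivalate
Product: 7 3-geranyl-5-[(E)-3-(pivaloyloxy)prop-2-enyl]phlorisobutyrophenone
Conditions: DBU, THF, −20 to 0 °C
Reagents that add atoms: none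
Why: second C-allylation at the only unsubstituted ring carbon by SN2 at the primary allylic bromide; an amidine base is used so that the enol ester is not transesterified.

Step 4
Reactants: 8 2-bromo-3,3-diethoxyprop-1-ene; 9 acetone
Product: 10 3-(diethoxymethyl)-2-methylbut-3-en-2-yl acetate
Conditions: t-BuLi (2 equiv), THF, −78 °C; acetone; then Ac2O, −78 to 0 °C
Reagents that add atoms: acetic anhydride, CC(=O)OC(C)=O
Why: bromine–lithium exchange gives 2-lithioacrolein acetal, which adds 1,2 to acetone; the tertiary lithium alkoxide is acetylated in the same flask.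

Step 5
Reactants: 10 3-(diethoxymethyl)-2-methylbut-3-en-2-yl acetate
Product: 11 3-formyl-2-methylbut-3-en-2-yl acetate (2-(2-acetoxypropan-2-yl)acrolein)
Conditions: oxalic acid (aq.), silica gel, CH2Cl2, 25 °C
Reagents that add atoms: water, O
Why: mild acetal hydrolysis frees the enal while the tertiary allylic acetate, the latent leaving group, stays in place.

Step 6
Reactants: 7 3-geranyl-5-[(E)-3-(pivaloyloxy)prop-2-enyl]phlorisobutyrophenone; 11 3-formyl-2-methylbut-3-en-2-yl acetate
Product: 13 adamantane carbinol (C1 isobutyryl, C5 geranyl, C8 Me2, C3 bearing the pivaloyloxyallyl arm and bonded to the carbinol carbon on C7; one carbinol epimer, not assigned), via bicyclic endo-aldehyde 12 (not isolated)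
Conditions: CsOH·H2O, O-allyl-N-(9-anthracenylmethyl)cinchoninium or -cinchonidinium bromide (10 mol %, pseudoenantiomer giving the required C5 configuration), 4 Å MS, CH2Cl2, −50 °C
Reagents that add atoms: none
Why: alkylative dearomatisation–annulation: Michael addition of C5 to the methylene terminus, E1cB loss of acetate, and Michael addition of C1 to the β,β-dimethyl enal close ring B (12), with the chiral ammonium ion pair setting C5 in the first C–C bond. The C7 aldehyde epimerises by enolisation, and only its endo epimer is drained by aldol addition of C3 to give 13, so C1 and C7 follow from C5.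

Step 7
Reactants: 13 adamantane carbinol; 14 (2-methylprop-1-en-1-yl)magnesium bromide
Product: 15 7-endo allylic methyl carbonate (C7–CH(OCO2Me)–CH=CMe2; either C27 epimer)
Conditions: CeCl3, THF, −78 to 0 °C; then ClCO2Me, −78 to 0 °C; NaHCO3 (aq.), MeOH work-up
Reagents that add atoms: methyl chloroformate, COC(=O)Cl
Why: retro-aldol of the alkoxide releases the endo C7 aldehyde, which the non-basic organocerium reagent captures before it can epimerise (retro-aldol/organocerium addition); the new alkoxide is carbonylated in situ and the labile enol carbonate of the dione falls off on work-up.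

Step 8
Reactants: 15 7-endo allylic methyl carbonate
Product: 16 1-isobutyryl-5-geranyl-7-endo-prenyl-8,8-dimethyl-3-[(E)-3-(pivaloyloxy)prop-2-enyl]bicyclo[3.3.1]nonane-2,4,9-trione (2-enol form)
Conditions: Pd(PPh3)4 (5 mol %), Bu3SnH, THF, 25 °C
Reagents that add atoms: none
Why: Tsuji–Trost-type allylic hydrogenolysis: zerovalent palladium ionises the carbonate and the tin-derived hydride is delivered to the less substituted allyl terminus C27, which should leave the trisubstituted (prenyl) alkene; C7 is not touched.

Step 9
Reactants: 16 7-endo-prenyl bicyclic trione with the enol pivalate arm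
Product: 18 cage aldehyde (the target skeleton with CHO on C23; C23 epimers), via mixed acylal 17 (not isolated)
Conditions: Mn(OAc)3·2H2O (2.5 equiv), degassed AcOH, 50 °C; then HCl (1 M aq.), THF, 25 °C
Reagents that add atoms: acetic acid (acetate in 17), CC(O)=O; water, O
Why: Mn(OAc)3 forms the trivalent manganese enolate of the 2-substituted 1,3-dione and inner-sphere electron transfer gives the planar C3 radical; the closest known reaction type is the oxidative free-radical cyclisation of 2-alkyl-1,3-diones by trivalent manganese, including tandem closures onto prenyl groups in related acylphloroglucinols. Ring C closes 7-exo-trig on C28 to give the tertiary C29 radical; ring D closes 5-exo-trig on C23 of the enol ester, and the α-acyloxy radical is oxidised by a second Mn(OAc)3 and captured by acetate as 17, which mild acid hydrolyses to 18. C3 is set by the cage: C28 can only reach the endo lobe, so the arm ends exo. C28 is set in the first closure: in the staggered transition state the C27–C28 bond must tilt off the C3···C7 axis, and tilt toward the C6 methylene, away from the C8 gem-dimethyl group, puts H28 under C4 and the CMe2 terminus toward C2, the arrangement of the target. C23 forms as a mixture that the next step erases. The step needs 7-exo over 8-endo attack, which the tertiary radical and exo mode favour, and no 6-exo mode exists because C27 is sp3. The geranyl alkenes cannot be reached from C3 because C5 is a bridgehead. Copper salts are left out so that the C29 radical lives long enough to add to the enol ester before the first closure reverts.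

Step 10
Reactants: 18 cage aldehyde
Product: 19 target (CNP0313870.1)
Conditions: RhCl(PPh3)3 (1.1 equiv), PhCN, 130 °C
Reagents that add atoms: none
Why: Tsuji–Wilkinson decarbonylation replaces C23–CHO by C23–H and turns the one uncontrolled centre into a CH2 group; ketones and trisubstituted alkenes are tolerated by the monovalent rhodium complex.

## Compound list

1 | phlorisobutyrophenone | CC(C)C(=O)c1c(O)cc(O)cc1O | starting material
2 | geranyl bromide | CC(C)=CCC/C(C)=C/CBr | starting material
3 | 3-geranylphlorisobutyrophenone | CC(C)=CCC/C(C)=C/Cc1c(O)cc(O)c(C(=O)C(C)C)c1O | intermediate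
4 | acrolein | C=CC=O | starting material
5 | pivaloyl bromide | CC(C)(C)C(=O)Br | starting material
6 | (E)-3-bromoprop-1-en-1-yl pivalate | BrC/C=C/OC(=O)C(C)(C)C | intermediate
7 | 3-geranyl-5-[(E)-3-(pivaloyloxy)prop-2-enyl]phlorisobutyrophenone | CC(C)=CCC/C(C)=C/Cc1c(O)c(C/C=C/OC(=O)C(C)(C)C)c(O)c(C(=O)C(C)C)c1O | intermediate
8 | 2-bromo-3,3-diethoxyprop-1-ene | C=C(Br)C(OCC)OCC | starting material
9 | acetone | CC(C)=O | starting material
10 | 3-(diethoxymethyl)-2-methylbut-3-en-2-yl acetate | C=C(C(OCC)OCC)C(C)(C)OC(C)=O | intermediate
11 | 3-formyl-2-methylbut-3-en-2-yl acetate | C=C(C=O)C(C)(C)OC(C)=O | intermediate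
12 | bicyclic endo-aldehyde (rings A and B; C7 formyl endo, equilibrating with its epimer) | CC(C)=CCC/C(C)=C/C[C@@]12C[C@@H](C=O)C(C)(C)[C@](C(=O)C(C)C)(C2=O)C(O)=C(C/C=C/OC(=O)C(C)(C)C)C1=O | intermediate
13 | adamantane carbinol (aldol adduct of C3 with the endo C7 aldehyde; carbinol epimer not assigned) | CC(C)=CCC/C(C)=C/C[C@@]12C[C@H]3C(O)[C@@](C/C=C/OC(=O)C(C)(C)C)(C1=O)C(=O)[C@@](C(=O)C(C)C)(C2=O)C3(C)C | intermediate
14 | (2-methylprop-1-en-1-yl)magnesium bromide | CC(C)=C[Mg]Br | starting material
15 | 7-endo allylic methyl carbonate (C27 epimer not assigned) | CC(C)=CCC/C(C)=C/C[C@@]12C[C@@H](C(OC(=O)OC)C=C(C)C)C(C)(C)[C@](C(=O)C(C)C)(C2=O)C(O)=C(C/C=C/OC(=O)C(C)(C)C)C1=O | intermediate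
16 | 7-endo-prenyl bicyclic trione with enol pivalate arm (cascade precursor) | CC(C)=CCC/C(C)=C/C[C@@]12C[C@@H](CC=C(C)C)C(C)(C)[C@](C(=O)C(C)C)(C2=O)C(O)=C(C/C=C/OC(=O)C(C)(C)C)C1=O | intermediate
17 | mixed acylal of the cage aldehyde (C23–CH(OAc)(OPiv); epimers at C23 and the acylal carbon) | CC(C)=CCC/C(C)=C/C[C@@]12C[C@H]3C[C@@H]4C(C)(C)C(C(OC(C)=O)OC(=O)C(C)(C)C)C[C@]4(C1=O)C(=O)[C@@](C(=O)C(C)C)(C2=O)C3(C)C | intermediate
18 | cage aldehyde (target skeleton with CHO on C23; C23 epimers) | CC(C)=CCC/C(C)=C/C[C@@]12C[C@H]3C[C@@H]4C(C)(C)C(C=O)C[C@]4(C1=O)C(=O)[C@@](C(=O)C(C)C)(C2=O)C3(C)C | intermediate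
19 | CNP0313870.1 | CC(C)=CCC/C(C)=C/C[C@@]12C[C@H]3C[C@@H]4C(C)(C)CC[C@]4(C1=O)C(=O)[C@@](C(=O)C(C)C)(C2=O)C3(C)C | target

## Step count and risks

Total step count: 10. Longest linear sequence: 7 steps (1, 3, 6, 7, 8, 9, 10).

**Step 9 (key step).** The most likely failure is closure of the C3 radical on the other face of C28=C29, with the C27–C28 bond tilting toward C8 instead of C6. This is made worse if the first closure reverts before the slower, polarity-mismatched 5-exo addition to the enol ester, and the result is erosion of the C28 configuration. The fallback replaces steric bias by allylic 1,3-strain control from a temporary C27 stereocentre. Setting out from 13, the organocerium addition of step 7 with aqueous work-up gives the 7-endo allylic alcohol F1 (the Felkin–Anh epimer). Dess–Martin oxidation gives the enone F2, and Luche reduction (NaBH4, CeCl3·7H2O, MeOH) delivers hydride anti to C8 and gives the C27-epimeric allylic alcohol F3. In F3 the C27 hydrogen has to lie in the alkene plane beside the (Z)-methyl group and the hydroxyl anti to the forming C3–C28 bond, which leaves only the tilt toward C6 open. The conditions of step 9 then give the hydroxy cage aldehyde F4, and decarbonylation as in step 10 gives the cage alcohol F5. Phenyl chlorothionoformate and pyridine give the thionocarbonate F6, and Barton–McCombie reduction (Bu3SnH, AIBN, toluene, 90 °C) returns to the route at 19.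

**Step 6.** The first conjugate addition may start at the arm-bearing carbon instead of the geranyl-bearing carbon, since both are alkylated ring carbons of similar nucleophilicity, and the enol ester may suffer partial loss under hydroxide. The fallback blocks the arm position with a group that is exchanged by a radical afterwards. Setting out from 3, N-bromosuccinimide (CH2Cl2, −78 °C) gives the ring bromide F7, whose brominated carbon should not open the sequence. The conditions of step 6 give the bromo adamantane carbinol F8. Keck radical allylation with tributyl[1-(pivaloyloxy)prop-2-enyl]stannane F9 (from 4, Bu3SnLi, then pivaloyl chloride) and AIBN in benzene at 80 °C puts the arm on the bridgehead radical and returns to the route at 13.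

**Step 8.** Hydride may be delivered to the wrong allyl terminus (C29), giving the 1,2-disubstituted alkene isomer instead of the prenyl group. The fallback builds the prenyl group from a terminal alkene. Setting out from 13, vinylmagnesium bromide with CeCl3 followed by Ac2O gives the 7-endo vinyl carbinol acetate F10. Pd(PPh3)4 with HCO2NH4 delivers hydride to the substituted terminus and gives the 7-endo allyl compound F11. Cross-metathesis with 2-methylbut-2-ene (second-generation Grubbs catalyst, CH2Cl2, 40 °C) returns to the route at 16.

Further compounds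
F1 | step 9 | 7-endo allylic alcohol, Felkin–Anh epimer at C27 | CC(C)=CCC/C(C)=C/C[C@@]12C[C@@H]([C@H](O)C=C(C)C)C(C)(C)[C@](C(=O)C(C)C)(C2=O)C(O)=C(C/C=C/OC(=O)C(C)(C)C)C1=O
F2 | step 9 | 7-endo enone (C27 ketone) | CC(C)=CCC/C(C)=C/C[C@@]12C[C@@H](C(=O)C=C(C)C)C(C)(C)[C@](C(=O)C(C)C)(C2=O)C(O)=C(C/C=C/OC(=O)C(C)(C)C)C1=O
F3 | step 9 | 7-endo allylic alcohol, C27 epimer of F1 | CC(C)=CCC/C(C)=C/C[C@@]12C[C@@H]([C@@H](O)C=C(C)C)C(C)(C)[C@](C(=O)C(C)C)(C2=O)C(O)=C(C/C=C/OC(=O)C(C)(C)C)C1=O
F4 | step 9 | C27-hydroxy cage aldehyde (CHO on C23; C23 epimers) | CC(C)=CCC/C(C)=C/C[C@@]12C[C@H]3[C@@H](O)[C@@H]4C(C)(C)C(C=O)C[C@]4(C1=O)C(=O)[C@@](C(=O)C(C)C)(C2=O)C3(C)C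
F5 | step 9 | C27-hydroxy cage compound | CC(C)=CCC/C(C)=C/C[C@@]12C[C@H]3[C@@H](O)[C@@H]4C(C)(C)CC[C@]4(C1=O)C(=O)[C@@](C(=O)C(C)C)(C2=O)C3(C)C
F6 | step 9 | C27 O-phenyl thionocarbonate of the cage alcohol | CC(C)=CCC/C(C)=C/C[C@@]12C[C@H]3[C@@H](OC(=S)Oc5ccccc5)[C@@H]4C(C)(C)CC[C@]4(C1=O)C(=O)[C@@](C(=O)C(C)C)(C2=O)C3(C)C
F7 | step 6 | 3-bromo-5-geranylphlorisobutyrophenone | CC(C)=CCC/C(C)=C/Cc1c(O)c(Br)c(O)c(C(=O)C(C)C)c1O
F8 | step 6 | bromo adamantane carbinol (Br on C3; carbinol epimer not assigned) | CC(C)=CCC/C(C)=C/C[C@@]12C[C@H]3C(O)[C@@](Br)(C1=O)C(=O)[C@@](C(=O)C(C)C)(C2=O)C3(C)C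
F9 | step 6 | tributyl[1-(pivaloyloxy)prop-2-enyl]stannane | CCCC[Sn](CCCC)(CCCC)C(C=C)OC(=O)C(C)(C)C
F10 | step 8 | 7-endo vinyl carbinol acetate (C27 epimer not assigned) | CC(C)=CCC/C(C)=C/C[C@@]12C[C@@H](C(OC(C)=O)C=C)C(C)(C)[C@](C(=O)C(C)C)(C2=O)C(O)=C(C/C=C/OC(=O)C(C)(C)C)C1=O
F11 | step 8 | 7-endo allyl bicyclic trione | CC(C)=CCC/C(C)=C/C[C@@]12C[C@@H](CC=C)C(C)(C)[C@](C(=O)C(C)C)(C2=O)C(O)=C(C/C=C/OC(=O)C(C)(C)C)C1=O
A1 | alternative 1 | 3,7-diprenyl bicyclic trione (7-endo) | CC(C)=CCC/C(C)=C/C[C@@]12C[C@@H](CC=C(C)C)C(C)(C)[C@](C(=O)C(C)C)(C2=O)C(O)=C(CC=C(C)C)C1=O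
A2 | alternative 1 | isopropenyl cage compound (isopropenyl on C23; C23 epimers) | CC(C)=CCC/C(C)=C/C[C@@]12C[C@H]3C[C@@H]4C(C)(C)C(C(C)=C)C[C@]4(C1=O)C(=O)[C@@](C(=O)C(C)C)(C2=O)C3(C)C
A3 | alternative 2 | spiro methylenecyclopentane bicyclic acid (CO2H on C7, C7 not defined) | CC(C)=CCC/C(C)=C/C[C@@]12CC(C(O)=O)C(C)(C)[C@](C(=O)C(C)C)(C2=O)C(=O)[C@]3(CCC(C)(C)C3=C)C1=O
A4 | alternative 3 | cage alkene core (C27=C28, bridgeheads C1 and C5 unsubstituted) | [C@@H]12C[C@H]3C=C4C(C)(C)CC[C@]4(C1=O)C(=O)[C@@H](C2=O)C3(C)C
A5 | alternative 3 | saturated cage core (bridgeheads C1 and C5 unsubstituted) | [C@@H]12C[C@H]3C[C@@H]4C(C)(C)CC[C@]4(C1=O)C(=O)[C@@H](C2=O)C3(C)C
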